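**Strategy.** Ring B of the hydroazulene is cut at C6–C7 and C9–C10. C7–C8–C9 then form an oxyallyl cation, and C10=C1–C5=C6 a diene whose two double bonds are exocyclic to ring A and therefore locked s-cis; C6 carries the silyloxy group that becomes the ester oxygen. One (4+3) cycloaddition forms both bonds, closes ring B, and leaves a C8 ketone (handle for the C8 methyl and C8=C9) and a C1=C5 alkene (handle for the angular methyl and H-5). The diene is the dienol silyl ether of a cyclopentene aldehyde made from (S)-terpinen-4-ol, whose carbinol carbon becomes C4 and fixes the absolute configuration.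

Key step: step 5

Atom labels: ring A = C1 (angular methyl), C2, C3, C4 (hydroxyl, isopropyl), C5 (H); ring B = C1, C5, C6 (ester oxygen), C7, C8 (methyl), C9, C10, with the alkene at C8=C9.
Assumption: commercial (S)-terpinen-4-ol is taken as enantiomerically pure; its carbinol carbon is carried unchanged to C4.
Remark: the three-carbon unit is brought in as 1,1,3,3-tetrabromopropan-2-one, because the parent 1,3-dibromo ketone ionises poorly to an oxyallyl cation; the two surplus bromines are removed in the same flask. C6 is made without control in step 5 and is written without configuration in 10–15; both epimers merge in ketone 16.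

**Step 1**
Reactants: 1 (S)-terpinen-4-ol
Product: 2 triethylsilyl ether of 1
Conditions: Et3SiOTf, 2,6-lutidine, CH2Cl2, 0 °C → rt
Reagents that add atoms: triethylsilyl trifluoromethanesulfonate, CC[Si](CC)(CC)OS(=O)(=O)C(F)(F)F
Why: Silyl ether formation from a hindered tertiary alcohol with a silyl triflate and 2,6-lutidine is routine, leaves the stereocentre untouched, and blocks retro-aldol cleavage of the β-oxygenated aldehyde made in step 2.

**Step 2**
Reactants: 2 triethylsilyl ether
Product: 4 keto aldehyde (3S)-6-oxo-3-(propan-2-yl)-3-[(triethylsilyl)oxy]heptanal, via ozonide 3 (not isolated)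
Conditions: O3, CH2Cl2, −78 °C; then PPh3, −78 °C → rt
Reagents that add atoms: ozone, [O-][O+]=O
Why: Ozonolysis with reductive work-up cleaves the only alkene to a methyl ketone and an aldehyde without touching the silyl ether or the stereocentre.

**Step 3**
Reactants: 4 keto aldehyde
Product: 5 cyclopentene aldehyde (5R)-2-methyl-5-(propan-2-yl)-5-[(triethylsilyl)oxy]cyclopent-1-ene-1-carbaldehyde
Conditions: piperidine, AcOH, PhMe, 70 °C, molecular sieves
Reagents that add atoms: none
Why: Amine-catalysed intramolecular aldol condensation, in which piperidine forms an enamine only at the aldehyde, its carbon (future C5) attacks the methyl ketone carbon (future C1) in a five-membered closure and dehydration gives the tetrasubstituted enal, the course known for 6-oxoheptanals under these conditions, whereas hydroxide would favour the acetylcyclopentene mode.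

**Step 4**
Reactants: 5 cyclopentene aldehyde
Product: 7 ring A dienol silyl ether (exocyclic C10=C1 and C5=C6; C6–OTIPS; (E) enol ether; C4–OTES), via lithium dienolate 6 (not isolated)
Conditions: LiTMP (n-BuLi, 2,2,6,6-tetramethylpiperidine), THF, −78 °C; then i-Pr3SiOTf, −78 → −20 °C
Reagents that add atoms: triisopropylsilyl trifluoromethanesulfonate, CC(C)[Si](C(C)C)(C(C)C)OS(=O)(=O)C(F)(F)F
Why: Kinetic γ-deprotonation of an enal and O-silylation of its dienolate, in which the lithium amide bound to the carbonyl oxygen takes a proton from the methyl group cis to the formyl group (syn effect) and not from the ring CH2 at C2 that equilibrating amine and silyl triflate conditions would favour, the cyclic deprotonation places oxygen on the inner side of the diene (a geometry erased later), and cold trapping precedes loss of the β-silyloxy group at C4.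

**Step 5**
Reactants: 7 ring A dienol silyl ether; 8 1,1,3,3-tetrabromopropan-2-one
Product: 11 bicyclic C8 ketone (C1=C5 alkene; C6–OTIPS as both epimers; C4–OTES), via dibromo-oxyallyl cation 9 (not isolated), via dibromo cycloadduct 10 (not isolated)
Conditions: Zn–Cu couple, B(OEt)3, THF, −15 °C → rt; then Zn–Cu couple, NH4Cl, MeOH, 0 °C → rt
Reagents that add atoms: none
Why: Zn reduces 8 to a zinc enolate that ionises to the 1,3-dibromo-2-oxyallyl cation 9, the electron-rich diene of 7 attacks it through C10 to give a cation spread over C1–C5–C6 and capped by the silyloxy oxygen, the zinc enolate carbon closes on C6, and Zn–Cu with NH4Cl then removes the two α-bromines in the same flask. This is the (4+3) cycloaddition of oxyallyl cations known for furans, cyclopentadiene, s-cis-locked 1,2-bis(alkylidene)cycloalkanes and oxygenated dienes, run in its stepwise polar form. Ring B closes by seven-membered attack of the enolate carbon on the silyl oxocarbenium carbon C6, which leaves C1=C5 at the ring fusion and the carbonyl at C8. C6 is the only stereocentre that survives (those at C7 and C9 vanish on debromination); it depends on the diene face taken relative to the C4 substituents and on the enol ether geometry, neither is controlled, and none is needed because C6 becomes a ketone in step 9. The step needs seven-ring closure in preference to five-ring closure at C1 and to loss of the silyl group after the first bond: ring A holds the diene s-cis, C6 is the unhindered oxocarbenium end whereas closure at C1 would build a quaternary spiro centre, the bulky TIPS group transfers slowly, and the symmetric three-carbon partner raises no regiochemical question.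

**Step 6**
Reactants: 11 bicyclic C8 ketone
Product: 13 enol triflate (C8–OTf; C8=C9), via potassium enolate 12 (not isolated)
Conditions: KN(SiMe3)2, THF, −78 °C; then PhNTf2, −78 → 0 °C
Reagents that add atoms: N-phenylbis(trifluoromethanesulfonimide), O=S(=O)(N(c1ccccc1)S(=O)(=O)C(F)(F)F)C(F)(F)F
Why: Kinetic enolate formation and O-triflation, in which the bulky amide removes a proton from C9, whose neighbour C10 is a plain methylene, in preference to C7, which is screened by the adjacent carbon bearing the triisopropylsilyloxy group, so the double bond is placed at C8=C9.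

**Step 7**
Reactants: 13 enol triflate
Product: 14 C8-methyl diene bis(silyl ether)
Conditions: MeZnCl, Pd(PPh3)4 (cat.), THF, rt → 50 °C
Reagents that add atoms: methylzinc chloride, C[Zn]Cl
Why: Negishi coupling of the alkenyl triflate with methylzinc chloride under zerovalent palladium catalysis replaces C–OTf by C–CH3 with the double bond held at C8=C9, and the silyl ethers and the tetrasubstituted alkene are inert.

**Step 8**
Reactants: 14 C8-methyl diene bis(silyl ether)
Product: 15 diol (C4–OH; C6–OH as both epimers)
Conditions: Bu4NF, THF, rt → 40 °C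
Reagents that add atoms: none
Why: Fluoride-induced desilylation removes both silyl ethers under non-acidic conditions that spare the tertiary allylic alcohol and frees the C4 hydroxyl needed to steer steps 10 and 11.

**Step 9**
Reactants: 15 diol
Product: 16 dienone (C6 ketone conjugated to C1=C5; C4–OH; C8=C9)
Conditions: MnO2, CH2Cl2, rt
Reagents that add atoms: none
Why: Allylic oxidation with MnO2 can only affect the secondary allylic C6 alcohol, merges both C6 epimers into one enone and is neutral enough for the tertiary allylic alcohol and the skipped diene.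

**Step 10**
Reactants: 16 dienone
Product: 19 trans-fused hydroxy ketone (C1 methyl cis to C4–OH; H-5 trans to the methyl), via dilithium enolate alkoxide 17 (not isolated), via cis-fused C5 epimer 18 (not isolated)
Conditions: Me2CuLi (excess), Et2O, −40 → 0 °C; aq. NH4Cl; then DBU (cat.), PhMe, rt
Reagents that add atoms: lithium dimethylcuprate, [Li+].C[Cu-]C
Why: Conjugate addition of a lithium dialkylcuprate to a β,β-disubstituted enone, in which the first equivalent forms the C4 alkoxide, methyl is then transferred to C1 on the ring A face that carries this alkoxide and lies opposite the isopropyl group (methyl cis to the C4 oxygen), and C5, formed by enolate protonation and epimerisable α to the ketone, is settled by the base in the trans-fused arrangement that keeps C6 away from the isopropyl group and lets the C4 hydroxyl hydrogen-bond to the carbonyl.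

**Step 11**
Reactants: 19 trans-fused hydroxy ketone
Product: 20 diol (3R,3aS,4S,8aR)-6,8a-dimethyl-3-(propan-2-yl)-1,2,3,3a,4,5,8,8a-octahydroazulene-3,4-diol
Conditions: Me4NBH(OAc)3, MeCN–AcOH, −30 → 0 °C
Reagents that add atoms: none
Why: Evans–Saksena reduction, in which the C4 hydroxyl exchanges onto boron and hydride is passed intramolecularly to the C6 carbonyl from the face on which the C4–O bond lies, giving the C6 carbinol anti to the C4 hydroxyl (6S, hydroxyl cis to H-5) while the alkene is untouched.

**Step 12**
Reactants: 20 diol; 21 O-acetylsalicyloyl chloride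
Product: 23 target salicylate CNP0379621.1, via O-acetylsalicylate ester 22 (not isolated)
Conditions: 21, pyridine, DMAP (cat.), CH2Cl2, 0 °C → rt; then pyrrolidine, rt
Reagents that add atoms: none
Why: DMAP-catalysed acylation of the secondary C6 alcohol by the acid chloride, which the tertiary C4 alcohol does not undergo, followed in the same flask by aminolysis of the activated aryl acetate, which is much faster than attack on the hindered secondary salicylate, frees the phenol and leaves all four stereocentres unchanged.

**Compound list**
1 | (S)-terpinen-4-ol, (1S)-4-methyl-1-(propan-2-yl)cyclohex-3-en-1-ol | CC1=CC[C@](O)(C(C)C)CC1 | starting material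
2 | triethyl{[(1S)-4-methyl-1-(propan-2-yl)cyclohex-3-en-1-yl]oxy}silane | CC1=CC[C@](O[Si](CC)(CC)CC)(C(C)C)CC1 | intermediate
3 | ozonide (1,2,4-trioxolane) of 2 across the former alkene, both diastereomers at the trioxolane carbons | CC12CC[C@@](O[Si](CC)(CC)CC)(C(C)C)CC(OO1)O2 | intermediate (not isolated)
4 | (3S)-6-oxo-3-(propan-2-yl)-3-[(triethylsilyl)oxy]heptanal | CC(=O)CC[C@@](O[Si](CC)(CC)CC)(C(C)C)CC=O | intermediate
5 | (5R)-2-methyl-5-(propan-2-yl)-5-[(triethylsilyl)oxy]cyclopent-1-ene-1-carbaldehyde | CC1=C(C=O)[C@](O[Si](CC)(CC)CC)(C(C)C)CC1 | intermediate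
6 | lithium dienolate of 5 (exocyclic methylene at C1, O–Li on the inner side of the diene) | C=C1CC[C@@](O[Si](CC)(CC)CC)(C(C)C)/C1=C/O[Li] | intermediate (not isolated)
7 | triethyl{[(1R,2E)-3-methylidene-1-(propan-2-yl)-2-({[tri(propan-2-yl)silyl]oxy}methylidene)cyclopentyl]oxy}silane | C=C1CC[C@@](O[Si](CC)(CC)CC)(C(C)C)/C1=C/O[Si](C(C)C)(C(C)C)C(C)C | intermediate
8 | 1,1,3,3-tetrabromopropan-2-one | BrC(Br)C(=O)C(Br)Br | starting material
9 | 1,3-dibromo-2-(bromozincoxy)allyl cation | Br[CH+]C(O[Zn]Br)=CBr | intermediate (not isolated)
10 | 7,9-dibromo derivative of 11 (bromide and C6 epimers) | O=C1C(Br)CC2=C(C(O[Si](C(C)C)(C(C)C)C(C)C)C1Br)[C@](O[Si](CC)(CC)CC)(C(C)C)CC2 | intermediate (not isolated)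
11 | (3R)-3-(propan-2-yl)-3-[(triethylsilyl)oxy]-4-{[tri(propan-2-yl)silyl]oxy}-2,3,4,5,7,8-hexahydroazulen-6(1H)-one (C8 ketone, C1=C5, C6 epimers) | O=C1CCC2=C(C(O[Si](C(C)C)(C(C)C)C(C)C)C1)[C@](O[Si](CC)(CC)CC)(C(C)C)CC2 | intermediate
12 | potassium enolate of 11 toward C9 | [K]OC1=CCC2=C(C(O[Si](C(C)C)(C(C)C)C(C)C)C1)[C@](O[Si](CC)(CC)CC)(C(C)C)CC2 | intermediate (not isolated)
13 | (3R)-3-(propan-2-yl)-3-[(triethylsilyl)oxy]-4-{[tri(propan-2-yl)silyl]oxy}-1,2,3,4,5,8-hexahydroazulen-6-yl trifluoromethanesulfonate (C6 epimers) | O=S(=O)(OC1=CCC2=C(C(O[Si](C(C)C)(C(C)C)C(C)C)C1)[C@](O[Si](CC)(CC)CC)(C(C)C)CC2)C(F)(F)F | intermediate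
14 | C8-methyl diene: 13 with CH3 in place of OTf (C8=C9, C1=C5, C6–OTIPS epimers, C4–OTES) | CC1=CCC2=C(C(O[Si](C(C)C)(C(C)C)C(C)C)C1)[C@](O[Si](CC)(CC)CC)(C(C)C)CC2 | intermediate
15 | (3R)-6-methyl-3-(propan-2-yl)-1,2,3,4,5,8-hexahydroazulene-3,4-diol (epimers at the secondary carbinol) | CC1=CCC2=C(C(O)C1)[C@](O)(C(C)C)CC2 | intermediate
16 | (3R)-3-hydroxy-6-methyl-3-(propan-2-yl)-2,3,5,8-tetrahydroazulen-4(1H)-one | CC1=CCC2=C(C(=O)C1)[C@](O)(C(C)C)CC2 | intermediate
17 | dilithium salt: C4 alkoxide and C5=C6 enolate of 19 | CC1=CC[C@@]2(C)CC[C@@](O[Li])(C(C)C)C2=C(O[Li])C1 | intermediate (not isolated)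
18 | cis-fused C5 epimer of 19 | CC1=CC[C@@]2(C)CC[C@@](O)(C(C)C)[C@H]2C(=O)C1 | intermediate (not isolated)
19 | (3R,3aR,8aR)-3-hydroxy-6,8a-dimethyl-3-(propan-2-yl)-2,3,3a,5,8,8a-hexahydroazulen-4(1H)-one (trans-fused) | CC1=CC[C@@]2(C)CC[C@@](O)(C(C)C)[C@@H]2C(=O)C1 | intermediate
20 | (3R,3aS,4S,8aR)-6,8a-dimethyl-3-(propan-2-yl)-1,2,3,3a,4,5,8,8a-octahydroazulene-3,4-diol | CC1=CC[C@@]2(C)CC[C@@](O)(C(C)C)[C@@H]2[C@@H](O)C1 | intermediate
21 | O-acetylsalicyloyl chloride, 2-(chlorocarbonyl)phenyl acetate | CC(=O)Oc1ccccc1C(Cl)=O | starting material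
22 | 2-acetoxybenzoate of 20 at the secondary hydroxyl | CC1=CC[C@@]2(C)CC[C@@](O)(C(C)C)[C@@H]2[C@@H](OC(=O)c2ccccc2OC(C)=O)C1 | intermediate (not isolated)
23 | (3R,3aS,4S,8aR)-3-hydroxy-6,8a-dimethyl-3-(propan-2-yl)-1,2,3,3a,4,5,8,8a-octahydroazulen-4-yl 2-hydroxybenzoate (CNP0379621.1) | CC1=CC[C@@]2(C)CC[C@@](O)(C(C)C)[C@@H]2[C@@H](OC(=O)c2ccccc2O)C1 | target

**Totals.** Total step count: 12. Longest linear sequence: 12 steps (1 → 23).

**Steps most likely to fail**

Step 5. After the first bond (C9–C10) has formed, the silyl group may be lost from the oxocarbenium ion or passed to the enolate oxygen before ring B closes. Closure may instead occur at C1 (five-membered), ZnBr2 may ionise the allylic C4 silyloxy group of the diene, and the inner silyloxy group may slow both bond formations. The fallback is a stepwise annulation that does not need the ring to close in the same event. It sets out from 7: alkylation at C10 with the 2-methoxyallyl cation (3-bromo-2-methoxyprop-1-ene, AgOCOCF3, Na2CO3, CH2Cl2, −78 °C), with loss of the silyl group, should give the methoxyallyl enal F1. Mild aqueous acid converts its enol ether into the methyl ketone of the keto enal F2. The boron enolate formed on the methyl side (n-Bu2BOTf, i-Pr2NEt, CH2Cl2, −78 °C) adds to the C6 aldehyde and closes ring B as the hydroxy ketone F3. Silylation with i-Pr3SiOTf and 2,6-lutidine returns to 11.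

Step 10. Methyl transfer may be slow at the tetrasubstituted enone, so that deprotonation at the doubly allylic C10 competes. The cuprate may take the face of the isopropyl group. Enolate protonation may leave the cis-fused C5 epimer, and the base used to correct it may open ring A by retro-aldol cleavage. The fallback installs the angular methyl by hydroxyl-directed cyclopropanation and reductive opening. It sets out from 15: TBSCl and imidazole silylate only the secondary C6 hydroxyl to give the mono silyl ether F4. Et2Zn and CH2I2 (Simmons–Smith, through the zinc alkoxide of the C4 hydroxyl) deliver CH2 to C1=C5 on the face of the C4 oxygen, giving the cyclopropane F5. Bu4NF gives the cyclopropyl diol F6, and Swern oxidation gives the cyclopropyl ketone F7. Li in NH3/THF should cleave the C5–CH2 bond, which overlaps with the carbonyl π system, leaving CH3 on C1 cis to the C4 oxygen; protonation of the enolate returns to 19.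

Step 6. Deprotonation at C7 may compete and give the regioisomeric triflate with a C7=C8 double bond, and a C7 enolate may expel the C6 silyloxy group. The fallback is a Shapiro route. It sets out from 11: condensation with 2,4,6-triisopropylbenzenesulfonyl hydrazide gives the sulfonyl hydrazone F8, with the sulfonamide nitrogen turned toward the less hindered C9 side. n-BuLi (2 equiv) removes the C9 proton syn to that nitrogen, loss of sulfinate and N2 gives the C8 alkenyllithium with the C8=C9 double bond, and MeI returns to 14 without passing through 13.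

**Further compounds**
F1 | step 5 | (5R)-2-(3-methoxybut-3-en-1-yl)-5-(propan-2-yl)-5-[(triethylsilyl)oxy]cyclopent-1-ene-1-carbaldehyde | COC(=C)CCC1=C(C=O)[C@](O[Si](CC)(CC)CC)(C(C)C)CC1
F2 | step 5 | (5R)-2-(3-oxobutyl)-5-(propan-2-yl)-5-[(triethylsilyl)oxy]cyclopent-1-ene-1-carbaldehyde | CC(=O)CCC1=C(C=O)[C@](O[Si](CC)(CC)CC)(C(C)C)CC1
F3 | step 5 | (3R)-4-hydroxy-3-(propan-2-yl)-3-[(triethylsilyl)oxy]-2,3,4,5,7,8-hexahydroazulen-6(1H)-one (carbinol epimers) | O=C1CCC2=C(C(O)C1)[C@](O[Si](CC)(CC)CC)(C(C)C)CC2
F4 | step 10 | 15 with the secondary hydroxyl as its tert-butyldimethylsilyl ether (C6 epimers) | CC1=CCC2=C(C(O[Si](C)(C)C(C)(C)C)C1)[C@](O)(C(C)C)CC2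
F5 | step 10 | F4 with a CH2 bridge across C1–C5 on the face of the C4 hydroxyl | CC1=CC[C@]23C[C@@]2(C(O[Si](C)(C)C(C)(C)C)C1)[C@](O)(C(C)C)CC3
F6 | step 10 | cyclopropyl diol from F5 (C6 epimers) | CC1=CC[C@]23C[C@@]2(C(O)C1)[C@](O)(C(C)C)CC3
F7 | step 10 | cyclopropyl ketone (C6 ketone flanking the C1–C5 cyclopropane, C4–OH) | CC1=CC[C@]23C[C@@]2(C(=O)C1)[C@](O)(C(C)C)CC3
F8 | step 6 | 2,4,6-triisopropylbenzenesulfonyl hydrazone of 11 | CC(C)c1cc(C(C)C)c(S(=O)(=O)NN=C2CCC3=C(C(O[Si](C(C)C)(C(C)C)C(C)C)C2)[C@](O[Si](CC)(CC)CC)(C(C)C)CC3)c(C(C)C)c1
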